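The ratio of partner in alpha to partner in eta was 4.08, but the ratio of triple plus tetra at the last readings was 3.39, which is smaller. I took this gap as a sign that partner thinned during a run.

the same everywhere: solid substrate 10 mM
- eta: partner 13 mM; capture agent 10 mM; run made earlier
- alpha: partner 53 mM; capture agent 10 mM; run made earlier
- north: partner 10.0 mM; capture agent 10.0 mM; time 5.0 min
- south-east: partner 15.0 mM; capture agent 10.0 mM; time 5.0 min
- east: partner 40.0 mM; capture agent 10.0 mM; time 5.0 min

| run | time / min | triple product / % | tetra adduct / % |
|---|---|---|---|
| eta | 0.833 | 2 | 0 |
| eta | 1.50 | 4 | 3 |
| eta | 2.50 | 7 | 7 |
| eta | 3.00 | 7 | 13 |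
| eta | 4.00 | 9 | 12 |
| eta | 5.00 | 12 | 16 |
| alpha | 0.333 | 4 | 1 |
| alpha | 1.00 | 3 | 13 |
| alpha | 2.00 | 9 | 42 |
| alpha | 2.50 | 7 | 57 |
| alpha | 4.00 | 8 | 82 |
| alpha | 5.00 | 3 | 92 |

(standard deviation of a reading: 1.5 percentage points)

- given per volume of solution although it is solid: solid substrate
- the analysis behind the earlier runs scatters by 1.5 percentage points, standard deviation
- at the start none of the solid substrate is in solution

- which of these holds the largest part of the solid substrate at the end of north (tetra adduct / triple product / mono adduct / solid substrate / double product)
- which of these holds the largest part of the solid substrate at the end of south-east (tetra adduct / triple product / mono adduct / solid substrate / double product)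
- which of these holds the largest part of the solid substrate at the end of east (tetra adduct / triple product / mono adduct / solid substrate / double product)
- final triple product in east, as a percentage of the solid substrate charged

In the first instants of alpha little showed. At 0.333 min, triple read 4% and tetra 1%, with a scatter of 1.5 percentage points. In the middle, at 2.00 min, tetra had climbed to 42%, while triple read 9%. Triple looked like a passing stage. At 5.00 min, the late share, triple plus tetra, read 95.0%.

I charged each late molecule 4 partners. I took mean partner as the charge less half of what was used, which gave 34.0 mM in alpha. From this I read the carrying dose, 179 mM·min: the mean partner times the time that brings a whole charge to late product. It is a reading and carries the scatter.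

For east I went round twice. The charged partner gave 112%, more than the charge. So I put the late share back into the mean partner. The loop closed at a late share of 71.7%, with mean partner 25.7 mM. The same loop gave 17.9% for north and 26.9% for south-east. North held 1.00 partner per solid substrate, less than the 4 of a tetra adduct, so partner was the limiting reagent there.

The forecast, calling the rate “roughly first order in partner”, named solid substrate for north, solid substrate for south-east and tetra adduct for east, with final triple product in east at 10%.

    starting material + partner → mono adduct (k = 1.10 L mol⁻¹ s⁻¹)
    partner + mono adduct → double product (k = 2.20 L mol⁻¹ s⁻¹)
    partner + double product → triple product (k = 4.10 L mol⁻¹ s⁻¹)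
    partner + triple product → tetra adduct (k = 2.20 L mol⁻¹ s⁻¹)
    solid substrate ⇌ starting material, rate k5*(cs5 - [starting material]) while solid is left; crystals form when [starting material] > cs5 (solubility = 4.60 mM, k = 0.0170 s⁻¹)
    mono adduct + capture agent → trapped intermediate (k = 0.270 L mol⁻¹ s⁻¹)

Final triple product in east was 7.46%. In south-east the answer was tetra adduct at 19.2%, not solid substrate, which held 6.28% while starting material in solution held 39.6%. The late share of east stood at 80.5%, against the 71.7% from the carrying dose. For the neighbour of east charged with 16 mM of partner, the same dose gives 28.7%, and that flask's late share stood at 31.2%.

(The data come from a simulation for an exercise; noise was put on by code.)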